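**Retrosynthetic overview**
- Target ⇐ desilylation and 1,2-reduction of an (S)-5-alkyl-5-silyloxycyclohex-2-enone; the quaternary centre controls the carbinol centre.
- Enone ⇐ enantioselective two-carbon ring expansion of a prochiral 3-alkyl-3-silyloxycyclobutanone with acetylene (nickel-catalysed C–C insertion). This key step makes the six-membered ring and the quaternary carbinol centre.
- Cyclobutanone ⇐ dichloroketene cycloaddition to the kinetic silyl enol ether of the chain methyl ketone, then dechlorination. The four-membered ring is formed first, the six-membered ring from it.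
- Methyl ketone ⇐ Lindlar reduction; sp3–sp3 Suzuki coupling with 6-bromohexan-2-one; Kumada coupling with bromobenzene; acetylide alkylation of 5-chloropent-1-yne with 7-bromohept-1-ene.

Assumption: all six starting materials are catalogue items, and of the two antipodes of the chiral ligand in step 8 the one that gives the S quaternary centre is used (the sense of induction has to be found by experiment).

**Route**

Step 1
Reactants: 1 5-chloropent-1-yne; 2 7-bromohept-1-ene
Product: 4 12-chlorododec-1-en-8-yne, via lithium acetylide 3 (not isolated)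
Conditions: n-BuLi, THF, −78 °C; then 2, DMPU, −78 °C to rt
Reagents that add atoms: none
Why: SN2 alkylation of a lithium acetylide (terminal-alkyne alkylation); the primary bromide reacts far faster than any primary chloride, so the chloride handle survives.

Step 2
Reactants: 4 12-chlorododec-1-en-8-yne; 5 bromobenzene
Product: 7 12-phenyldodec-1-en-8-yne, via alkylmagnesium chloride 6 (not isolated)
Conditions: Mg turnings (I2 activation), THF, reflux; then 5, PdCl2(dppf) (2 mol%), THF, 0 °C to 50 °C
Reagents that add atoms: none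
Why: Kumada–Corriu coupling of a primary alkyl Grignard reagent with an aryl bromide; the 4-alkynyl Grignard has no favourable cyclisation mode and the wide-bite-angle dppf ligand suppresses β-hydride elimination.

Step 3
Reactants: 7 12-phenyldodec-1-en-8-yne; 8 6-bromohexan-2-one
Product: 10 18-phenyloctadec-14-yn-2-one, via alkylborane 9 (not isolated)
Conditions: 9-BBN (1.05 equiv), THF, 0 °C to rt; then 8, Pd(OAc)2 (4 mol%), PCy3 (8 mol%), K3PO4·H2O, THF, rt
Reagents that add atoms: none
Why: anti-Markovnikov hydroboration of the terminal alkene (much faster than the internal alkyne with 9-BBN) followed by B-alkyl Suzuki–Miyaura sp3–sp3 coupling with a primary alkyl bromide; the mild phosphate base tolerates the methyl ketone.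

Step 4
Reactants: 10 18-phenyloctadec-14-yn-2-one
Product: 11 (14Z)-18-phenyloctadec-14-en-2-one
Conditions: H2 (1 atm), Lindlar catalyst (Pd on CaCO3, poisoned with Pb(OAc)2), quinoline, EtOAc, rt
Reagents that add atoms: none
Why: Lindlar semi-hydrogenation; syn delivery of H2 on the poisoned palladium surface sets the Z alkene, and ketone and arene are untouched.

Step 5
Reactants: 11 (14Z)-18-phenyloctadec-14-en-2-one
Product: 13 triethyl{[(14Z)-18-phenyloctadeca-1,14-dien-2-yl]oxy}silane, via lithium enolate 12 (not isolated)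
Conditions: LDA (commercial solution, 1.1 equiv), THF, −78 °C; then Et3SiCl, −78 °C to 0 °C
Reagents that add atoms: chlorotriethylsilane, CC[Si](Cl)(CC)CC
Why: kinetic deprotonation of a methyl ketone at the methyl group and O-silylation (kinetic silyl enol ether formation).

Step 6
Reactants: 13 triethyl{[(14Z)-18-phenyloctadeca-1,14-dien-2-yl]oxy}silane; 14 dichloroacetyl chloride
Product: 16 rac-2,2-dichloro-3-[(12Z)-16-phenylhexadec-12-en-1-yl]-3-[(triethylsilyl)oxy]cyclobutan-1-one, via dichloroketene 15 (not isolated)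
Conditions: 14 (1.3 equiv, slow addition), Et3N (1.4 equiv), hexane, 0 °C to rt
Reagents that add atoms: none
Why: ketene–enol ether [2+2] cycloaddition; the nucleophilic CH2 terminus bonds to the ketene carbonyl carbon (3-silyloxy regiochemistry), amine-generated dichloroketene adds to the electron-rich enol ether and not to the isolated Z alkene, and the new stereocentre is racemic and vanishes in step 7.

Step 7
Reactants: 16 rac-2,2-dichloro-3-[(12Z)-16-phenylhexadec-12-en-1-yl]-3-[(triethylsilyl)oxy]cyclobutan-1-one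
Product: 17 3-[(12Z)-16-phenylhexadec-12-en-1-yl]-3-[(triethylsilyl)oxy]cyclobutan-1-one
Conditions: Zn dust, NH4Cl, MeOH, rt
Reagents that add atoms: none
Why: reductive dechlorination of an α,α-dichloroketone by zinc (zinc enolate protonated in situ), which leaves a prochiral, mirror-symmetric cyclobutanone.

Step 8
Reactants: 17 3-[(12Z)-16-phenylhexadec-12-en-1-yl]-3-[(triethylsilyl)oxy]cyclobutan-1-one; 18 acetylene
Product: 19 (5S)-5-[(12Z)-16-phenylhexadec-12-en-1-yl]-5-[(triethylsilyl)oxy]cyclohex-2-en-1-one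
Conditions: Ni(cod)2 (10 mol%), chiral monodentate ligand L* (BINOL phosphoramidite of bis(1-phenylethyl)amine, 20 mol%), 18 (about 1.5 equiv, fed over 8 h as a dilute THF solution), toluene, 60 °C
Reagents that add atoms: none
Why: Proposed new method: zerovalent nickel carrying one bulky chiral ligand joins the strained C=O of 17 and acetylene by oxidative cyclisation, strain-driven β-carbon elimination then cleaves one of the two enantiotopic C(acyl)–CH2 bonds (the chiral pocket chooses which, and this sets the 5S centre), and C–C reductive elimination closes the cyclohexenone; the quaternary carbon has no β-hydrogen and the silyl ether is a poor leaving group, so reductive elimination should outrun β-oxygen elimination, and the slow acetylene feed holds back alkyne cyclotrimerisation; the closest known reaction type is the zerovalent-nickel/phosphine-catalysed insertion of internal alkynes into 3,3-disubstituted cyclobutanones (two-carbon ring expansion), which has not been shown with acetylene itself on a 3-silyloxy substrate with selection between the enantiotopic bonds.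

Step 9
Reactants: 19 (5S)-5-[(12Z)-16-phenylhexadec-12-en-1-yl]-5-[(triethylsilyl)oxy]cyclohex-2-en-1-one
Product: 20 (1S,5S)-5-[(12Z)-16-phenylhexadec-12-en-1-yl]-5-[(triethylsilyl)oxy]cyclohex-2-en-1-ol
Conditions: NaBH4, CeCl3·7H2O, MeOH/THF, −78 °C
Reagents that add atoms: none
Why: Luche 1,2-reduction; in the favoured half-chair the silyloxy group is pseudo-axial (smaller A value than the alkyl chain) and shields its own face, so hydride adds anti to it and the new hydroxyl ends cis to the C5 oxygen (1S).

Step 10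
Reactants: 20 (1S,5S)-5-[(12Z)-16-phenylhexadec-12-en-1-yl]-5-[(triethylsilyl)oxy]cyclohex-2-en-1-ol
Product: 21 (1S,3S)-1-[(12Z)-16-phenylhexadec-12-en-1-yl]cyclohex-4-ene-1,3-diol
Conditions: TBAF (1 M in THF), THF, 0 °C to 40 °C
Reagents that add atoms: none
Why: fluoride-mediated cleavage of the tertiary triethylsilyl ether (desilylation); no ketone is left, so elimination is not possible, and no stereocentre is touched.

**Compound list**
1 | 5-chloropent-1-yne | C#CCCCCl | starting material
2 | 7-bromohept-1-ene | C=CCCCCCBr | starting material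
3 | lithium 5-chloropent-1-yn-1-ide | [Li]C#CCCCCl | intermediate
4 | 12-chlorododec-1-en-8-yne | C=CCCCCCC#CCCCCl | intermediate
5 | bromobenzene | Brc1ccccc1 | starting material
6 | chloro(dodec-11-en-4-yn-1-yl)magnesium | Cl[Mg]CCCC#CCCCCCC=C | intermediate
7 | 12-phenyldodec-1-en-8-yne | C=CCCCCCC#CCCCc1ccccc1 | intermediate
8 | 6-bromohexan-2-one | CC(=O)CCCCBr | starting material
9 | 9-(12-phenyldodec-8-yn-1-yl)-9-borabicyclo[3.3.1]nonane | c1ccccc1CCCC#CCCCCCCCB2C3CCCC2CCC3 | intermediate
10 | 18-phenyloctadec-14-yn-2-one | CC(=O)CCCCCCCCCCCC#CCCCc1ccccc1 | intermediate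
11 | (14Z)-18-phenyloctadec-14-en-2-one | CC(=O)CCCCCCCCCCC/C=C\CCCc1ccccc1 | intermediate
12 | lithium (14Z)-18-phenyloctadeca-1,14-dien-2-olate | [Li]OC(=C)CCCCCCCCCCC/C=C\CCCc1ccccc1 | intermediate
13 | triethyl{[(14Z)-18-phenyloctadeca-1,14-dien-2-yl]oxy}silane | C=C(O[Si](CC)(CC)CC)CCCCCCCCCCC/C=C\CCCc1ccccc1 | intermediate
14 | dichloroacetyl chloride | ClC(Cl)C(=O)Cl | starting material
15 | dichloroketene | ClC(Cl)=C=O | intermediate
16 | rac-2,2-dichloro-3-[(12Z)-16-phenylhexadec-12-en-1-yl]-3-[(triethylsilyl)oxy]cyclobutan-1-one | O=C1CC(O[Si](CC)(CC)CC)(CCCCCCCCCCC/C=C\CCCc2ccccc2)C1(Cl)Cl | intermediate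
17 | 3-[(12Z)-16-phenylhexadec-12-en-1-yl]-3-[(triethylsilyl)oxy]cyclobutan-1-one | O=C1CC(O[Si](CC)(CC)CC)(CCCCCCCCCCC/C=C\CCCc2ccccc2)C1 | intermediate
18 | acetylene | C#C | starting material
19 | (5S)-5-[(12Z)-16-phenylhexadec-12-en-1-yl]-5-[(triethylsilyl)oxy]cyclohex-2-en-1-one | O=C1C=CC[C@@](O[Si](CC)(CC)CC)(CCCCCCCCCCC/C=C\CCCc2ccccc2)C1 | intermediate
20 | (1S,5S)-5-[(12Z)-16-phenylhexadec-12-en-1-yl]-5-[(triethylsilyl)oxy]cyclohex-2-en-1-ol | O[C@@H]1C=CC[C@@](O[Si](CC)(CC)CC)(CCCCCCCCCCC/C=C\CCCc2ccccc2)C1 | intermediate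
21 | (1S,3S)-1-[(12Z)-16-phenylhexadec-12-en-1-yl]cyclohex-4-ene-1,3-diol | O[C@@H]1C=CC[C@@](O)(CCCCCCCCCCC/C=C\CCCc2ccccc2)C1 | target

**Step count and risks**
Total steps: 10. Longest linear sequence: 10 steps (fully linear from 1).

The three steps most likely to fail:

Step 8 (new reaction). Acetylene may oligomerise on nickel, the β-silyloxy alkylnickel stage may eliminate, and the enantioselectivity is untested. The fallback uses known chemistry, sets out from ketone 11 and comes back to the route at target 21. A boron aldol of 11 with acrolein, using the Ipc2BCl antipode that gives the 3R adduct (Et3N, Et2O, −78 °C), gives (3R,17Z)-3-hydroxy-21-phenylhenicosa-1,17-dien-5-one F1; if the ee is short, a Sharpless kinetic resolution with Ti(OiPr)4, L-(+)-DIPT and TBHP consumes the 3S alcohol. Chelation-controlled allylation of the β-hydroxy ketone (allyltrifluorosilane, Et3N, or allylSnBu3 with MgBr2·OEt2) gives (3R,5S,17Z)-21-phenyl-5-(prop-2-en-1-yl)henicosa-1,17-diene-3,5-diol F2. Ring-closing metathesis with the first-generation Grubbs catalyst RuCl2(=CHPh)(PCy3)2 (dilute CH2Cl2, rt; this catalyst leaves the internal Z alkene alone) gives the trans-diol (1S,3R)-1-[(12Z)-16-phenylhexadec-12-en-1-yl]cyclohex-4-ene-1,3-diol F3. Chelation control gives this trans relationship, so the secondary allylic alcohol is then inverted by a Mitsunobu reaction (4-nitrobenzoic acid, PPh3, DIAD) to (1S,5S)-5-hydroxy-5-[(12Z)-16-phenylhexadec-12-en-1-yl]cyclohex-2-en-1-yl 4-nitrobenzoate F4, and K2CO3 in MeOH releases 21.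

Step 9 (facial selectivity of the reduction). The preference for attack anti to the silyloxy group rests on a conformational argument and may be modest or even reversed. The fallback sets out from enone 19 and comes back at 20; it makes the step stereoconvergent instead of relying on substrate control. The reduction is run as before, and the unwanted epimer (1R,5S)-5-[(12Z)-16-phenylhexadec-12-en-1-yl]-5-[(triethylsilyl)oxy]cyclohex-2-en-1-ol F5 is separated. Mitsunobu inversion (4-nitrobenzoic acid, PPh3, DIAD) converts it into (1S,5S)-5-[(12Z)-16-phenylhexadec-12-en-1-yl]-5-[(triethylsilyl)oxy]cyclohex-2-en-1-yl 4-nitrobenzoate F6, and K2CO3 in MeOH returns 20.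

Step 6 (ketene cycloaddition). The 3-silyloxy-2,2-dichlorocyclobutanone can ring-open in a retro-aldol sense, and dichloroketene may attack the Z alkene. The fallback sets out from silyl enol ether 13 and comes back at cyclobutanone 17 without any ketene; it builds the four-membered ring by double alkylation of an acyl-anion equivalent. N-Chlorosuccinimide converts 13 into (14Z)-1-chloro-18-phenyloctadec-14-en-2-one F7. Chloromethyllithium (ICH2Cl, MeLi·LiBr, −78 °C to rt) gives the epichlorohydrin analogue rac-2-(chloromethyl)-2-[(12Z)-16-phenylhexadec-12-en-1-yl]oxirane F8. 2-Lithio-1,3-dithiane followed by a second equivalent of n-BuLi opens the epoxide and closes the ring to 2-[(12Z)-16-phenylhexadec-12-en-1-yl]-5,9-dithiaspiro[3.5]nonan-2-ol F9. Silylation (Et3SiOTf, 2,6-lutidine) gives triethyl({2-[(12Z)-16-phenylhexadec-12-en-1-yl]-5,9-dithiaspiro[3.5]nonan-2-yl}oxy)silane F10, and dithioacetal cleavage (MeI, CaCO3, aqueous MeCN) returns 17.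

**Further compounds**
F1 | step 8 | (3R,17Z)-3-hydroxy-21-phenylhenicosa-1,17-dien-5-one | O[C@@H](C=C)CC(=O)CCCCCCCCCCC/C=C\CCCc1ccccc1
F2 | step 8 | (3R,5S,17Z)-21-phenyl-5-(prop-2-en-1-yl)henicosa-1,17-diene-3,5-diol | O[C@@H](C=C)C[C@](O)(CCCCCCCCCCC/C=C\CCCc1ccccc1)CC=C
F3 | step 8 | (1S,3R)-1-[(12Z)-16-phenylhexadec-12-en-1-yl]cyclohex-4-ene-1,3-diol | O[C@H]1C=CC[C@@](O)(CCCCCCCCCCC/C=C\CCCc2ccccc2)C1
F4 | step 8 | (1S,5S)-5-hydroxy-5-[(12Z)-16-phenylhexadec-12-en-1-yl]cyclohex-2-en-1-yl 4-nitrobenzoate | O=C(O[C@@H]1C=CC[C@@](O)(CCCCCCCCCCC/C=C\CCCc2ccccc2)C1)c1ccc(cc1)[N+](=O)[O-]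
F5 | step 9 | (1R,5S)-5-[(12Z)-16-phenylhexadec-12-en-1-yl]-5-[(triethylsilyl)oxy]cyclohex-2-en-1-ol | O[C@H]1C=CC[C@@](O[Si](CC)(CC)CC)(CCCCCCCCCCC/C=C\CCCc2ccccc2)C1
F6 | step 9 | (1S,5S)-5-[(12Z)-16-phenylhexadec-12-en-1-yl]-5-[(triethylsilyl)oxy]cyclohex-2-en-1-yl 4-nitrobenzoate | O=C(O[C@@H]1C=CC[C@@](O[Si](CC)(CC)CC)(CCCCCCCCCCC/C=C\CCCc2ccccc2)C1)c1ccc(cc1)[N+](=O)[O-]
F7 | step 6 | (14Z)-1-chloro-18-phenyloctadec-14-en-2-one | ClCC(=O)CCCCCCCCCCC/C=C\CCCc1ccccc1
F8 | step 6 | rac-2-(chloromethyl)-2-[(12Z)-16-phenylhexadec-12-en-1-yl]oxirane | ClCC1(CCCCCCCCCCC/C=C\CCCc2ccccc2)CO1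
F9 | step 6 | 2-[(12Z)-16-phenylhexadec-12-en-1-yl]-5,9-dithiaspiro[3.5]nonan-2-ol | OC1(CCCCCCCCCCC/C=C\CCCc2ccccc2)CC2(C1)SCCCS2
F10 | step 6 | triethyl({2-[(12Z)-16-phenylhexadec-12-en-1-yl]-5,9-dithiaspiro[3.5]nonan-2-yl}oxy)silane | CC[Si](CC)(CC)OC1(CCCCCCCCCCC/C=C\CCCc2ccccc2)CC2(C1)SCCCS2
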